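**Strategy**

Everything rests on closing the furan-2(5H)-one ring at its C4(sp2)–C5(sp3) bond, which creates the only stereocentre. A side-chain aldehyde with both trisubstituted alkenes already set and a (Z)-β-iodoenoyl chloride combine to a racemic 1-chloroalkyl ester in which O1–C5, C2 and the cis C3=C4 unit are in place. A chiral nickel catalyst with manganese then joins the alkenyl iodide carbon (C4) to the oxygen-bearing chloride carbon (C5). The step exploits the planar, oxygen-stabilised radical at lactone carbon C5: both enantiomers of the precursor should converge on the (R)-butenolide in one operation. Double desilylation completes the synthesis.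

Key step: step 9

Remark: the sense of induction of the nickel/bis(oxazoline) catalyst in step 9 cannot be predicted with confidence; the route is written for the ligand antipode that delivers (R) at C5, both antipodes being available.

**Route**

Step 1
Reactants: 1 dihydro-β-ionone, 4-(2,6,6-trimethylcyclohex-1-en-1-yl)butan-2-one
Product: 3 2-(but-3-yn-1-yl)-1,3,3-trimethylcyclohex-1-ene, via enol phosphate 2 (not isolated)
Conditions: LiN(i-Pr)2 (1.05 equiv), THF, −78 °C; ClP(O)(OEt)2, −78 °C → rt; then LiN(i-Pr)2 (2.3 equiv), −78 °C → rt; aq. NH4Cl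
Reagents that add atoms: none
Why: Kinetic deprotonation at the methyl group, O-phosphorylation and base-induced elimination of the enol phosphate (the Negishi alkyne synthesis from methyl ketones) should give the terminal alkyne and leave the tetrasubstituted ring alkene untouched.

Step 2
Reactants: 3 2-(but-3-yn-1-yl)-1,3,3-trimethylcyclohex-1-ene
Product: 5 (3E)-4-methyl-6-(2,6,6-trimethylcyclohex-1-en-1-yl)hex-3-en-1-ol, via alkenylalane 4 (not isolated)
Conditions: Me3Al (2 equiv), Cp2ZrCl2 (0.25 equiv), ClCH2CH2Cl, rt; evaporate; n-BuLi (1 equiv), hexane/THF, 0 °C; ethylene oxide, 0 °C → rt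
Reagents that add atoms: trimethylaluminium C[Al](C)C; ethylene oxide C1CO1
Why: Zirconium-catalysed syn-methylalumination (Negishi carboalumination) places CH3 and Al cis with the metal at the terminus, and the derived alanate should open ethylene oxide with retention, fixing the (E)-trisubstituted alkene.

Step 3
Reactants: 5 (3E)-4-methyl-6-(2,6,6-trimethylcyclohex-1-en-1-yl)hex-3-en-1-ol
Product: 6 2-[(3E)-6-bromo-3-methylhex-3-en-1-yl]-1,3,3-trimethylcyclohex-1-ene
Conditions: CBr4, PPh3, CH2Cl2, 0 °C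
Reagents that add atoms: carbon tetrabromide BrC(Br)(Br)Br
Why: Appel bromination of a primary, non-allylic alcohol under neutral conditions should not disturb the alkene geometry.

Step 4
Reactants: 6 2-[(3E)-6-bromo-3-methylhex-3-en-1-yl]-1,3,3-trimethylcyclohex-1-ene; 7 tert-butyl(diphenyl)(prop-2-yn-1-yloxy)silane
Product: 10 (3E,7E)-4-({[tert-butyl(diphenyl)silyl]oxy}methyl)-8-methyl-10-(2,6,6-trimethylcyclohex-1-en-1-yl)deca-3,7-dien-1-ol, via Grignard reagent 8 (not isolated), via alkenylcopper 9 (not isolated)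
Conditions: Mg, Et2O, reflux; CuBr·SMe2 (1.0 equiv), Et2O/Me2S, −45 °C; 7, −25 °C; then LiC≡C-n-Pr, HMPA, ethylene oxide, −40 → 0 °C
Reagents that add atoms: ethylene oxide C1CO1
Why: Normant syn-carbocupration of the terminal alkyne in diethyl ether puts the alkyl group on the internal carbon with copper cis to it, and the mixed alkynyl cuprate should open ethylene oxide with retention, so the long chain and the new CH2CH2OH arm end up cis (3E by the CIP rules); the bulky, weakly coordinating silyl ether disfavours the chelation-controlled regioisomer.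

Step 5
Reactants: 10 (3E,7E)-4-({[tert-butyl(diphenyl)silyl]oxy}methyl)-8-methyl-10-(2,6,6-trimethylcyclohex-1-en-1-yl)deca-3,7-dien-1-ol
Product: 11 (3E,7E)-4-({[tert-butyl(diphenyl)silyl]oxy}methyl)-8-methyl-10-(2,6,6-trimethylcyclohex-1-en-1-yl)deca-3,7-dienal
Conditions: Dess–Martin periodinane, pyridine, CH2Cl2, 0 °C; crude product used at once
Reagents that add atoms: none
Why: Buffered Dess–Martin oxidation is a fast, neutral oxidation of the primary homoallylic alcohol and should give the β,γ-unsaturated aldehyde without migration of the alkene into conjugation.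

Step 6
Reactants: 7 tert-butyl(diphenyl)(prop-2-yn-1-yloxy)silane
Product: 13 4-{[tert-butyl(diphenyl)silyl]oxy}but-2-ynoic acid, via lithium acetylide 12 (not isolated)
Conditions: n-BuLi, THF, −78 °C; CO2; dilute HCl
Reagents that add atoms: carbon dioxide O=C=O
Why: Deprotonation of the terminal alkyne and carboxylation of the lithium acetylide is a standard route to ynoic acids.

Step 7
Reactants: 13 4-{[tert-butyl(diphenyl)silyl]oxy}but-2-ynoic acid
Product: 14 (2Z)-4-{[tert-butyl(diphenyl)silyl]oxy}-3-iodobut-2-enoic acid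
Conditions: NaI, AcOH, 70 °C
Reagents that add atoms: sodium iodide [Na+].[I-]
Why: Conjugate addition of iodide and anti protonation (anti-hydroiodination of an ynoic acid) should give the (Z)-β-iodoacrylic acid with iodine cis to the carboxyl group; the bulky silyl ether should tolerate warm acetic acid.

Step 8
Reactants: 14 (2Z)-4-{[tert-butyl(diphenyl)silyl]oxy}-3-iodobut-2-enoic acid
Product: 15 (2Z)-4-{[tert-butyl(diphenyl)silyl]oxy}-3-iodobut-2-enoyl chloride
Conditions: 1-chloro-N,N,2-trimethylprop-1-en-1-amine, CH2Cl2, 0 °C → rt; concentrate, use crude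
Reagents that add atoms: 1-chloro-N,N,2-trimethylprop-1-en-1-amine CC(C)=C(Cl)N(C)C
Why: Neutral acid chloride formation with an α-chloroenamine avoids HCl and free chloride, which could exchange the vinylic iodide or isomerise the alkene.

Step 9
Reactants: 11 (3E,7E)-4-({[tert-butyl(diphenyl)silyl]oxy}methyl)-8-methyl-10-(2,6,6-trimethylcyclohex-1-en-1-yl)deca-3,7-dienal; 15 (2Z)-4-{[tert-butyl(diphenyl)silyl]oxy}-3-iodobut-2-enoyl chloride
Product: 17 (5R)-4-({[tert-butyl(diphenyl)silyl]oxy}methyl)-5-[(2E,6E)-3-({[tert-butyl(diphenyl)silyl]oxy}methyl)-7-methyl-9-(2,6,6-trimethylcyclohex-1-en-1-yl)nona-2,6-dien-1-yl]furan-2(5H)-one, via 1-chloroalkyl ester 16 (not isolated)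
Conditions: ZnCl2 (2 mol%), CH2Cl2, −20 → 0 °C; solvent exchange; then NiBr2(glyme) (10 mol%), chiral indane-fused bis(oxazoline) (12 mol%), Mn powder (3 equiv), NaI (0.5 equiv), DMA, 0 °C, slow addition, 5 mM
Reagents that add atoms: none
Why: Proposed new method: ZnCl2-catalysed addition of acyl chloride 15 to the carbonyl group of 11 (a known route to 1-chloroalkyl esters) should give racemic 16, after which zerovalent nickel inserts into the alkenyl C–I bond, the alkenylnickel (reduced by Mn to the univalent state) abstracts halogen from C5, and the planar α-acyloxy radical is recaptured at nickel to give a six-membered alkenyl(alkyl) nickelacycle of trivalent nickel that reductively eliminates the C4–C5 bond. The closest known reaction types are the nickel/bis(oxazoline)-catalysed enantioconvergent couplings of racemic 1-haloalkyl esters (made in situ from aldehyde and acyl halide) with organozinc reagents, and the nickel-catalysed asymmetric reductive coupling of alkenyl halides with secondary alkyl halides; new here is the intramolecular, ring-closing reductive variant. The five-membered lactone closes by C(sp2)–C(sp3) reductive elimination from the nickelacycle, not by a 5-endo radical attack on the enoate. The C5 stereocentre is set by the chiral bis(oxazoline) ligand on nickel during radical capture and reductive elimination, so both enantiomers of 16 should converge on (5R)-17. The step needs site selectivity (oxidative addition at C–I, radical formation at C–Cl), retention of the Z geometry that holds C2 and C5 cis, and cyclisation in preference to intermolecular coupling; the weak, oxygen-activated C–Cl bond, the pre-set (Z)-iodoenoate, the inert remote alkenes and slow addition at high dilution should secure these.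

Step 10
Reactants: 17 (5R)-4-({[tert-butyl(diphenyl)silyl]oxy}methyl)-5-[(2E,6E)-3-({[tert-butyl(diphenyl)silyl]oxy}methyl)-7-methyl-9-(2,6,6-trimethylcyclohex-1-en-1-yl)nona-2,6-dien-1-yl]furan-2(5H)-one
Product: 18 (6E)-neomanoalide, (5R)-4-(hydroxymethyl)-5-[(2E,6E)-3-(hydroxymethyl)-7-methyl-9-(2,6,6-trimethylcyclohex-1-en-1-yl)nona-2,6-dien-1-yl]furan-2(5H)-one
Conditions: HF·pyridine, pyridine, THF, 0 °C → rt
Reagents that add atoms: none
Why: Fluoride cleavage of both primary silyl ethers under buffered, non-basic conditions should spare the butenolide and not epimerise its γ-stereocentre.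

**Compound list**

1 | dihydro-β-ionone, 4-(2,6,6-trimethylcyclohex-1-en-1-yl)butan-2-one | CC(=O)CCC1=C(C)CCCC1(C)C | starting material
2 | diethyl 4-(2,6,6-trimethylcyclohex-1-en-1-yl)but-1-en-2-yl phosphate | C=C(CCC1=C(C)CCCC1(C)C)OP(=O)(OCC)OCC | intermediate
3 | 2-(but-3-yn-1-yl)-1,3,3-trimethylcyclohex-1-ene | C#CCCC1=C(C)CCCC1(C)C | intermediate
4 | dimethyl[(1E)-2-methyl-4-(2,6,6-trimethylcyclohex-1-en-1-yl)but-1-en-1-yl]alane | C[Al](C)/C=C(\C)CCC1=C(C)CCCC1(C)C | intermediate
5 | (3E)-4-methyl-6-(2,6,6-trimethylcyclohex-1-en-1-yl)hex-3-en-1-ol | OCC/C=C(\C)CCC1=C(C)CCCC1(C)C | intermediate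
6 | 2-[(3E)-6-bromo-3-methylhex-3-en-1-yl]-1,3,3-trimethylcyclohex-1-ene | BrCC/C=C(\C)CCC1=C(C)CCCC1(C)C | intermediate
7 | tert-butyl(diphenyl)(prop-2-yn-1-yloxy)silane | C#CCO[Si](c1ccccc1)(c1ccccc1)C(C)(C)C | starting material
8 | [(3E)-4-methyl-6-(2,6,6-trimethylcyclohex-1-en-1-yl)hex-3-en-1-yl]magnesium bromide | Br[Mg]CC/C=C(\C)CCC1=C(C)CCCC1(C)C | intermediate
9 | [(1E,5E)-2-({[tert-butyl(diphenyl)silyl]oxy}methyl)-6-methyl-8-(2,6,6-trimethylcyclohex-1-en-1-yl)octa-1,5-dien-1-yl]copper | [Cu]/C=C(/CO[Si](c1ccccc1)(c1ccccc1)C(C)(C)C)CC/C=C(\C)CCC1=C(C)CCCC1(C)C | intermediate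
10 | (3E,7E)-4-({[tert-butyl(diphenyl)silyl]oxy}methyl)-8-methyl-10-(2,6,6-trimethylcyclohex-1-en-1-yl)deca-3,7-dien-1-ol | OCC/C=C(/CO[Si](c1ccccc1)(c1ccccc1)C(C)(C)C)CC/C=C(\C)CCC1=C(C)CCCC1(C)C | intermediate
11 | (3E,7E)-4-({[tert-butyl(diphenyl)silyl]oxy}methyl)-8-methyl-10-(2,6,6-trimethylcyclohex-1-en-1-yl)deca-3,7-dienal | O=CC/C=C(/CO[Si](c1ccccc1)(c1ccccc1)C(C)(C)C)CC/C=C(\C)CCC1=C(C)CCCC1(C)C | intermediate
12 | (3-{[tert-butyl(diphenyl)silyl]oxy}prop-1-yn-1-yl)lithium | [Li]C#CCO[Si](c1ccccc1)(c1ccccc1)C(C)(C)C | intermediate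
13 | 4-{[tert-butyl(diphenyl)silyl]oxy}but-2-ynoic acid | OC(=O)C#CCO[Si](c1ccccc1)(c1ccccc1)C(C)(C)C | intermediate
14 | (2Z)-4-{[tert-butyl(diphenyl)silyl]oxy}-3-iodobut-2-enoic acid | OC(=O)/C=C(\I)CO[Si](c1ccccc1)(c1ccccc1)C(C)(C)C | intermediate
15 | (2Z)-4-{[tert-butyl(diphenyl)silyl]oxy}-3-iodobut-2-enoyl chloride | ClC(=O)/C=C(\I)CO[Si](c1ccccc1)(c1ccccc1)C(C)(C)C | intermediate
16 | (3E,7E)-1-chloro-4-({[tert-butyl(diphenyl)silyl]oxy}methyl)-8-methyl-10-(2,6,6-trimethylcyclohex-1-en-1-yl)deca-3,7-dien-1-yl (2Z)-4-{[tert-butyl(diphenyl)silyl]oxy}-3-iodobut-2-enoate (racemic at C1) | ClC(C/C=C(/CO[Si](c1ccccc1)(c1ccccc1)C(C)(C)C)CC/C=C(\C)CCC1=C(C)CCCC1(C)C)OC(=O)/C=C(\I)CO[Si](c1ccccc1)(c1ccccc1)C(C)(C)C | intermediate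
17 | (5R)-4-({[tert-butyl(diphenyl)silyl]oxy}methyl)-5-[(2E,6E)-3-({[tert-butyl(diphenyl)silyl]oxy}methyl)-7-methyl-9-(2,6,6-trimethylcyclohex-1-en-1-yl)nona-2,6-dien-1-yl]furan-2(5H)-one | CC1=C(CC/C(C)=C/CC/C(=C\C[C@H]2OC(=O)C=C2CO[Si](c3ccccc3)(c3ccccc3)C(C)(C)C)CO[Si](c3ccccc3)(c3ccccc3)C(C)(C)C)C(C)(C)CCC1 | intermediate
18 | (6E)-neomanoalide, (5R)-4-(hydroxymethyl)-5-[(2E,6E)-3-(hydroxymethyl)-7-methyl-9-(2,6,6-trimethylcyclohex-1-en-1-yl)nona-2,6-dien-1-yl]furan-2(5H)-one | CC1=C(CC/C(C)=C/CC/C(=C\C[C@H]2OC(=O)C=C2CO)CO)C(C)(C)CCC1 | target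

**Step count**

Total: 10 steps. Longest linear sequence: 7 steps (steps 1–5, 9, 10).

**Steps most likely to fail**

1. Step 9 (Proposed new method). Several processes could defeat it:
   - enolisation or O-acylation of the β,γ-unsaturated aldehyde instead of chloro ester formation;
   - capture of the C5 radical by the nickel centre of a second molecule, because the ester prefers its extended conformation, leading to oligomers;
   - weak facial discrimination at radical capture, or a racemic background ring closure;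
   - premature reduction of the C–I or C–Cl bond.

   Fallback (known chemistry), setting out from 11 and 14 and coming back at 17: acid 14 would be esterified with Me3SiCHN2 in toluene/MeOH to methyl (2Z)-4-{[tert-butyl(diphenyl)silyl]oxy}-3-iodobut-2-enoate F1. A catalytic asymmetric Nozaki–Hiyama–Kishi alkenylation of 11 with F1 (CrCl2 cat., NiCl2 cat., chiral oxazoline–sulfonamide ligand, Mn, Me3SiCl, LiCl, MeCN, rt) should give methyl (2Z,4R,6E,10E)-3,7-bis({[tert-butyl(diphenyl)silyl]oxy}methyl)-4-hydroxy-11-methyl-13-(2,6,6-trimethylcyclohex-1-en-1-yl)trideca-2,6,10-trienoate F2. Its cis hydroxy ester should lactonise on mild acid work-up (PPTS) to 17. Here the C4–C5 bond forms intermolecularly and the ring closes at oxygen.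

2. Step 4. Chelation of copper by the propargylic oxygen could reverse the regiochemistry of carbocupration and be followed by β-elimination to an allene; the alkenylcopper may also open ethylene oxide sluggishly or homocouple.

   Fallback, setting out from 6 and coming back at 10: alkylation of sodium triethyl phosphonoacetate with 6 (NaH, NaI, DMF, 60 °C) would give ethyl (5E)-2-(diethoxyphosphoryl)-6-methyl-8-(2,6,6-trimethylcyclohex-1-en-1-yl)oct-5-enoate F3. Horner–Wadsworth–Emmons reaction with 3-[(4-methoxybenzyl)oxy]propanal (NaH, THF) should give mainly ethyl (2E)-5-[(4-methoxybenzyl)oxy]-2-[(3E)-4-methyl-6-(2,6,6-trimethylcyclohex-1-en-1-yl)hex-3-en-1-yl]pent-2-enoate F4, purified from its geometric isomer by chromatography. Reduction with i-Bu2AlH would give (2E)-5-[(4-methoxybenzyl)oxy]-2-[(3E)-4-methyl-6-(2,6,6-trimethylcyclohex-1-en-1-yl)hex-3-en-1-yl]pent-2-en-1-ol F5. Silylation (t-BuPh2SiCl, imidazole) would give tert-butyl({(2E)-5-[(4-methoxybenzyl)oxy]-2-[(3E)-4-methyl-6-(2,6,6-trimethylcyclohex-1-en-1-yl)hex-3-en-1-yl]pent-2-en-1-yl}oxy)diphenylsilane F6, and DDQ (CH2Cl2, pH 7 buffer) would release 10.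

3. Step 5. The β,γ-alkene of the aldehyde may migrate into conjugation during oxidation or handling, or the aldehyde may decompose on silica.

   Fallback, setting out from 6 and 7 (through alkenylcopper 9 as in step 4) and coming back at 11: the cuprate would be trapped with racemic triethyl(oxiran-2-ylmethoxy)silane instead of ethylene oxide to give (4E,8E)-5-({[tert-butyl(diphenyl)silyl]oxy}methyl)-9-methyl-11-(2,6,6-trimethylcyclohex-1-en-1-yl)-1-[(triethylsilyl)oxy]undeca-4,8-dien-2-ol F7. Selective methanolysis of the triethylsilyl ether (PPTS, MeOH, 0 °C) would give (4E,8E)-5-({[tert-butyl(diphenyl)silyl]oxy}methyl)-9-methyl-11-(2,6,6-trimethylcyclohex-1-en-1-yl)undeca-4,8-diene-1,2-diol F8. Glycol cleavage (NaIO4, THF/pH 7 buffer, 0 °C) should release 11 under neutral conditions without an alcohol oxidation.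

Further compounds
F1 | step 9 | methyl (2Z)-4-{[tert-butyl(diphenyl)silyl]oxy}-3-iodobut-2-enoate | COC(=O)/C=C(\I)CO[Si](c1ccccc1)(c1ccccc1)C(C)(C)C
F2 | step 9 | methyl (2Z,4R,6E,10E)-3,7-bis({[tert-butyl(diphenyl)silyl]oxy}methyl)-4-hydroxy-11-methyl-13-(2,6,6-trimethylcyclohex-1-en-1-yl)trideca-2,6,10-trienoate | COC(=O)/C=C(\[C@H](O)C/C=C(/CO[Si](c1ccccc1)(c1ccccc1)C(C)(C)C)CC/C=C(\C)CCC1=C(C)CCCC1(C)C)CO[Si](c1ccccc1)(c1ccccc1)C(C)(C)C
F3 | step 4 | ethyl (5E)-2-(diethoxyphosphoryl)-6-methyl-8-(2,6,6-trimethylcyclohex-1-en-1-yl)oct-5-enoate | CCOC(=O)C(CC/C=C(\C)CCC1=C(C)CCCC1(C)C)P(=O)(OCC)OCC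
F4 | step 4 | ethyl (2E)-5-[(4-methoxybenzyl)oxy]-2-[(3E)-4-methyl-6-(2,6,6-trimethylcyclohex-1-en-1-yl)hex-3-en-1-yl]pent-2-enoate | CCOC(=O)/C(CC/C=C(\C)CCC1=C(C)CCCC1(C)C)=C/CCOCc1ccc(OC)cc1
F5 | step 4 | (2E)-5-[(4-methoxybenzyl)oxy]-2-[(3E)-4-methyl-6-(2,6,6-trimethylcyclohex-1-en-1-yl)hex-3-en-1-yl]pent-2-en-1-ol | OC/C(CC/C=C(\C)CCC1=C(C)CCCC1(C)C)=C/CCOCc1ccc(OC)cc1
F6 | step 4 | tert-butyl({(2E)-5-[(4-methoxybenzyl)oxy]-2-[(3E)-4-methyl-6-(2,6,6-trimethylcyclohex-1-en-1-yl)hex-3-en-1-yl]pent-2-en-1-yl}oxy)diphenylsilane | CC(C)(C)[Si](c1ccccc1)(c1ccccc1)OC/C(CC/C=C(\C)CCC1=C(C)CCCC1(C)C)=C/CCOCc1ccc(OC)cc1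
F7 | step 5 | (4E,8E)-5-({[tert-butyl(diphenyl)silyl]oxy}methyl)-9-methyl-11-(2,6,6-trimethylcyclohex-1-en-1-yl)-1-[(triethylsilyl)oxy]undeca-4,8-dien-2-ol | CC[Si](CC)(CC)OCC(O)C/C=C(/CO[Si](c1ccccc1)(c1ccccc1)C(C)(C)C)CC/C=C(\C)CCC1=C(C)CCCC1(C)C
F8 | step 5 | (4E,8E)-5-({[tert-butyl(diphenyl)silyl]oxy}methyl)-9-methyl-11-(2,6,6-trimethylcyclohex-1-en-1-yl)undeca-4,8-diene-1,2-diol | OCC(O)C/C=C(/CO[Si](c1ccccc1)(c1ccccc1)C(C)(C)C)CC/C=C(\C)CCC1=C(C)CCCC1(C)C
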